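(All runs are simulated from invented constants; the scatter is artificial.)

Every D charged stands at any moment as free D, as X or as something we do not read, and these three sum to 100%. We apply this balance to the earlier runs, maple and larch, to forecast the flask.

in all of them: D 0.050 M

| flask | Q | Z | remark | time |
|---|---|---|---|---|
| maple | 1.3 equiv | 1 equiv | run made earlier |  |
| larch | 3 equiv | 1 equiv | run made earlier |  |
| flask | 2.00 equiv | 1.00 equiv |  | 15 d |

| run | time / d | X / % | D / % |
|---|---|---|---|
| maple | 0.500 | 7 | 63 |
| maple | 1.04 | 10 | 48 |
| maple | 2.00 | 12 | 30 |
| maple | 4.00 | 11 | 24 |
| maple | 10.0 | 4 | 10 |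
| larch | 0.500 | 11 | 56 |
| larch | 1.04 | 13 | 41 |
| larch | 2.00 | 22 | 31 |
| larch | 4.00 | 21 | 23 |
| larch | 10.0 | 9 | 13 |

(standard deviation of a reading: 2 percentage points)

- a reading or a percentage of X counts all its forms, free or not
- a reading of D is of its free form alone

1. time up to 15 d at which X stands highest
2. the amount of X, in percent of the D charged, at that time

At 2.00 d, where X reads highest in both runs, free D reads 30% in maple and 31% in larch, nearly the same. The unread rest, however, is 58.0% in maple and 47.0% in larch. So the extra Q shows up in the split of lost D between X and the rest, its selectivity.

The bench rule, with the charges of D and Z held as they stand in both runs, is a straight line: take maple's peak reading as the large term and add a correction, the gain in peak reading per equivalent of Q, s, 5.9 percentage points. For the flask, we reckon 16.1% near 2.00 d, with 2 points of scatter on each reading behind it. The rule has a lower border: the ratio of maple's peak reading to s is 2.04 equivalents, more than maple's 1.3, so the line leaves 4.35% of X at no Q. If X is made from Q, the line must bend somewhere below maple's charge, but the flask's 2.00 equiv lies between the charges of the two runs.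

The forecast gives 17% at 2.7 d, reasoning that “Q mainly changes how much of that loss ends up as X”. It agrees with our split but puts the height above ours and the time later than ours.

The simulation gives 16.0% at 2.16 d, so the forecast's height holds within its margin, while its time is too late by a factor of 1.25. Our reckoned 16.1% lies 0.10 points from the flask's height.

    2 D → E (k = 0.330 /M/h)
    D + X ⇌ L, settled at all times (K = 17.0 /M)
    D + Q ⇌ X (K = 6.80 /M, k = 0.120 /M/h)
    Z + Q ⇌ G (K = 210 /M, k = 0.300 /M/h)

In the flask at 1.06 d, the step 2 D → E uses D 1.8 times as fast as D + Q → X, by the forward rate of each step alone. At the flask's best time, E holds 49.2% of the D charged and X 16.0%.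

For a neighbour flask charged with 5.00 equiv of Q, s gives 33.8%. The computed peak there is 34.9%.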